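**Retrosynthetic overview**
- Feature: in the dihydrobenzofuran (O1, C2, C3, C3a, C7a) the ether carbon C2 is benzylic to the syringyl ring and para to its free 4-OH. The O1–C2 bond is therefore the bond a phenol makes when it adds to a para-quinone methide.
- Disconnection 1: the C5–vinyl bond, made by Heck coupling of a ring A C5 bromide with 3,5-bis(silyloxy)styrene, followed by desilylation.
- Disconnection 2 (key): O1–C2, leading back to an (S)-2,3-diarylpropan-1-ol whose syringol unit is dehydrogenated with Ag2O. C3 alone directs C2.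
- Disconnection 3: C2–C3, made by Evans alkylation of the ring A arylacetyl imide with a syringyl benzylic bromide from syringaldehyde. The imide comes from 4-bromo-2-methoxyphenol by allylation, Claisen shift and oxidative cleavage.
- Ring order: the three benzene rings are bought, and the dihydrofuran is the only ring made, at step 13.

Key step: step 13

Assumption: the target is the (2R,3S)-trans isomer encoded in the SMILES, so the (S)-configured 4-benzyloxazolidinone is used. Its chelated enolate alkylation gives the S centre that becomes C3.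

**Step 1**
Reactants: 1 4-bromo-2-methoxyphenol; 2 allyl bromide
Product: 3 1-(allyloxy)-4-bromo-2-methoxybenzene
Conditions: K2CO3, acetone, reflux
Reagents that add atoms: none
Why: Williamson ether synthesis, in which the phenoxide displaces the allylic bromide by SN2 while the aryl bromide stays inert.

**Step 2**
Reactants: 3 1-(allyloxy)-4-bromo-2-methoxybenzene
Product: 5 2-allyl-4-bromo-6-methoxyphenol, via ortho-dienone 4 (not isolated)
Conditions: N,N-diethylaniline, 200 °C
Reagents that add atoms: none
Why: Aromatic Claisen rearrangement, in which the [3,3] shift can end productively only at the one unsubstituted ortho carbon and dienone 4 then tautomerises to the phenol.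

**Step 3**
Reactants: 5 2-allyl-4-bromo-6-methoxyphenol
Product: 6 1-allyl-5-bromo-3-methoxy-2-(methoxymethoxy)benzene
Conditions: MOMCl, i-Pr2NEt, CH2Cl2, 0 °C to rt
Reagents that add atoms: chloromethyl methyl ether (MOMCl), COCCl
Why: O-alkylation (acetal protection) of the flanked phenol with the small, reactive MOMCl gives a group that tolerates the coming oxidants, strong base and hydride yet leaves under mild acid that spares the aryl bromide.

**Step 4**
Reactants: 6 1-allyl-5-bromo-3-methoxy-2-(methoxymethoxy)benzene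
Product: 8 2-[5-bromo-3-methoxy-2-(methoxymethoxy)phenyl]acetaldehyde, via vicinal diol 7 (not isolated)
Conditions: OsO4 (cat.), NaIO4, 2,6-lutidine, dioxane–H2O, rt
Reagents that add atoms: OsO4, O=[Os](=O)(=O)=O; NaIO4, [Na+].[O-]I(=O)(=O)=O
Why: Lemieux–Johnson oxidation, in which catalytic dihydroxylation of the only alkene gives diol 7 and periodate glycol cleavage removes the terminal carbon, with the lutidine buffer protecting the acetal and the enolisable aldehyde.

**Step 5**
Reactants: 8 2-[5-bromo-3-methoxy-2-(methoxymethoxy)phenyl]acetaldehyde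
Product: 9 2-[5-bromo-3-methoxy-2-(methoxymethoxy)phenyl]acetic acid
Conditions: NaClO2, NaH2PO4, 2-methyl-2-butene, t-BuOH–H2O, 0 °C to rt
Reagents that add atoms: NaClO2, [Na+].[O-]Cl=O
Why: Pinnick oxidation converts the aldehyde to the acid at buffered pH, and the alkene scavenger removes hypochlorous acid before it can chlorinate the electron-rich ring.

**Step 6**
Reactants: 9 2-[5-bromo-3-methoxy-2-(methoxymethoxy)phenyl]acetic acid; 10 (S)-4-benzyloxazolidin-2-one
Product: 12 (S)-4-benzyl-3-{2-[5-bromo-3-methoxy-2-(methoxymethoxy)phenyl]acetyl}oxazolidin-2-one, via mixed pivalic anhydride 11 (not isolated)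
Conditions: PivCl, Et3N, THF, −20 °C; then LiCl, 10, −20 °C to rt
Reagents that add atoms: pivaloyl chloride, CC(C)(C)C(=O)Cl (its atoms stay only in intermediate 11)
Why: N-acylation of the Evans auxiliary through a mixed anhydride, in which the LiCl-activated oxazolidinone attacks the less hindered arylacetyl carbonyl and pivalate leaves.

**Step 7**
Reactants: 13 syringaldehyde
Product: 14 3,5-dimethoxy-4-(methoxymethoxy)benzaldehyde
Conditions: MOMCl, i-Pr2NEt, CH2Cl2, 0 °C to rt
Reagents that add atoms: chloromethyl methyl ether (MOMCl), COCCl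
Why: O-alkylation (acetal protection) of the acidic para-formyl phenol uses the same group as on ring A, so that both can be removed in one operation.

**Step 8**
Reactants: 14 3,5-dimethoxy-4-(methoxymethoxy)benzaldehyde
Product: 15 [3,5-dimethoxy-4-(methoxymethoxy)phenyl]methanol
Conditions: NaBH4, MeOH, 0 °C
Reagents that add atoms: none
Why: Borohydride carbonyl reduction leaves the acetal and the methyl ethers untouched.

**Step 9**
Reactants: 15 [3,5-dimethoxy-4-(methoxymethoxy)phenyl]methanol
Product: 16 5-(bromomethyl)-1,3-dimethoxy-2-(methoxymethoxy)benzene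
Conditions: CBr4, PPh3, CH2Cl2, 0 °C; used at once
Reagents that add atoms: carbon tetrabromide, BrC(Br)(Br)Br
Why: Appel reaction, in which bromide displaces the alkoxyphosphonium ion under near-neutral conditions that keep the acid-labile MOM group on this electron-rich benzylic system.

**Step 10**
Reactants: 12 (S)-4-benzyl-3-{2-[5-bromo-3-methoxy-2-(methoxymethoxy)phenyl]acetyl}oxazolidin-2-one; 16 5-(bromomethyl)-1,3-dimethoxy-2-(methoxymethoxy)benzene
Product: 18 (S)-4-benzyl-3-{(S)-2-[5-bromo-3-methoxy-2-(methoxymethoxy)phenyl]-3-[3,5-dimethoxy-4-(methoxymethoxy)phenyl]propanoyl}oxazolidin-2-one, via sodium Z-enolate 17 (not isolated)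
Conditions: NaN(SiMe3)2, THF, −78 °C; then 16, −78 to −40 °C; AcOH quench at low temperature
Reagents that add atoms: NaN(SiMe3)2, [Na+].C[Si](C)(C)[N-][Si](C)(C)C (sodium stays only in intermediate 17)
Why: Evans asymmetric alkylation, in which the sodium-chelated Z-enolate 17 is shielded on one face by the C4 benzyl group, so the benzylic bromide enters from the other face, forms the C2–C3 bond and sets the future C3 as S.

**Step 11**
Reactants: 18 (S)-4-benzyl-3-{(S)-2-[5-bromo-3-methoxy-2-(methoxymethoxy)phenyl]-3-[3,5-dimethoxy-4-(methoxymethoxy)phenyl]propanoyl}oxazolidin-2-one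
Product: 19 (S)-2-[5-bromo-3-methoxy-2-(methoxymethoxy)phenyl]-3-[3,5-dimethoxy-4-(methoxymethoxy)phenyl]propan-1-ol
Conditions: LiBH4, H2O (1 equiv), Et2O–THF, 0 °C
Reagents that add atoms: none
Why: Reductive cleavage of the Evans imide, in which hydride attacks the exocyclic carbonyl and takes it to the primary alcohol under weakly basic conditions, so the acidic alpha-aryl centre is not epimerised and the auxiliary is released intact.

**Step 12**
Reactants: 19 (S)-2-[5-bromo-3-methoxy-2-(methoxymethoxy)phenyl]-3-[3,5-dimethoxy-4-(methoxymethoxy)phenyl]propan-1-ol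
Product: 20 (S)-4-bromo-2-[1-hydroxy-3-(4-hydroxy-3,5-dimethoxyphenyl)propan-2-yl]-6-methoxyphenol
Conditions: HCl (cat.), MeOH, 40 °C
Reagents that add atoms: none
Why: Acid-catalysed acetal methanolysis frees both phenols, while the aryl bromide, the methyl ethers, the primary alcohol and the non-enolisable stereocentre have no pathway to react.

**Step 13**
Reactants: 20 (S)-4-bromo-2-[1-hydroxy-3-(4-hydroxy-3,5-dimethoxyphenyl)propan-2-yl]-6-methoxyphenol
Product: 22 4-[(2R,3S)-5-bromo-3-(hydroxymethyl)-7-methoxy-2,3-dihydrobenzofuran-2-yl]-2,6-dimethoxyphenol, via para-quinone methide 21 (not isolated)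
Conditions: Ag2O (1.2 equiv), CH2Cl2–acetone, rt, dark; filtration through Celite
Reagents that add atoms: none
Why: The oxidant takes the phenolic hydrogen of the syringol and then one benzylic hydrogen of C2 (net loss of H2, Ag2O ending as silver metal and water), which gives para-quinone methide 21; the ring A phenol then adds to its exocyclic carbon C2 in an oxa-1,6-conjugate addition that re-aromatises the syringyl ring and forms O1–C2. The closest known reaction type is the Ag2O or DDQ dehydrogenation of 2,6-disubstituted 4-alkylphenols to para-quinone methides followed by capture by a tethered nucleophile, the same event that closes phenylcoumaran rings in lignan and stilbene-dimer biogenesis. The ring O1–C2–C3–C3a–C7a closes in the 5-exo-trig mode, because the attacked C2=C1' bond lies outside the new ring. C2 is the only new stereocentre and is governed by C3: the oxygen should reach the flat methide on the face that puts the syringyl group anti to the C3 hydroxymethyl group (2R), and because 22 keeps its free 4-OH the closure remains reversible, so any cis material can drain to the more stable trans isomer. The step needs site-selective oxidation, which the substrate provides because the syringol (two methoxy groups, para alkyl group) is the more easily oxidised phenol whereas the ring A phenol carries a withdrawing para bromine, and the C9 hydroxyl is no competitor since its addition would build a four-membered ring. Keeping the oxidant close to one equivalent should protect 22, itself a 4-substituted syringol, from a second dehydrogenation.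

**Step 14**
Reactants: 22 4-[(2R,3S)-5-bromo-3-(hydroxymethyl)-7-methoxy-2,3-dihydrobenzofuran-2-yl]-2,6-dimethoxyphenol
Product: 23 (2R,3S)-5-bromo-2-{4-[(tert-butyldimethylsilyl)oxy]-3,5-dimethoxyphenyl}-3-{[(tert-butyldimethylsilyl)oxy]methyl}-7-methoxy-2,3-dihydrobenzofuran
Conditions: TBSCl, imidazole, DMF, rt
Reagents that add atoms: tert-butyldimethylsilyl chloride (TBSCl), CC(C)(C)[Si](C)(C)Cl
Why: Imidazole-promoted silylation caps the syringyl phenol and the C9 alcohol, which removes the free 4-OH that would let the hot amine base of the Heck step reopen O1–C2 through the quinone methide.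

**Step 15**
Reactants: 24 3,5-dihydroxybenzaldehyde
Product: 25 3,5-bis[(tert-butyldimethylsilyl)oxy]benzaldehyde
Conditions: TBSCl, imidazole, DMF, rt
Reagents that add atoms: tert-butyldimethylsilyl chloride (TBSCl), CC(C)(C)[Si](C)(C)Cl
Why: Imidazole-promoted silylation of both phenols removes the acidic protons that would quench the ylide of the next step.

**Step 16**
Reactants: 25 3,5-bis[(tert-butyldimethylsilyl)oxy]benzaldehyde
Product: 26 3,5-bis[(tert-butyldimethylsilyl)oxy]styrene
Conditions: Ph3PCH3Br, n-BuLi, THF, 0 °C; then 25, 0 °C to rt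
Reagents that add atoms: methyltriphenylphosphonium bromide, C[P+](c1ccccc1)(c1ccccc1)c1ccccc1.[Br-]
Why: Wittig methylenation with the preformed non-stabilised ylide gives the terminal alkene, and no free base remains to attack the aryl silyl ethers.

**Step 17**
Reactants: 23 (2R,3S)-5-bromo-2-{4-[(tert-butyldimethylsilyl)oxy]-3,5-dimethoxyphenyl}-3-{[(tert-butyldimethylsilyl)oxy]methyl}-7-methoxy-2,3-dihydrobenzofuran; 26 3,5-bis[(tert-butyldimethylsilyl)oxy]styrene
Product: 27 tetrakis-O-(tert-butyldimethylsilyl)gnetucleistol F, (2R,3S), E-alkene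
Conditions: Pd2(dba)3 (cat.), [HP(t-Bu)3]BF4 (cat.), Cy2NMe, dioxane, 50 °C
Reagents that add atoms: none
Why: Mizoroki–Heck reaction, in which zerovalent palladium bearing P(t-Bu)3 inserts into the electron-rich C5–Br bond, and syn-carbopalladation at the unsubstituted styrene carbon followed by syn-beta-hydride elimination gives the E-stilbene without touching C2 or C3.

**Step 18**
Reactants: 27 tetrakis-O-(tert-butyldimethylsilyl)gnetucleistol F
Product: 28 gnetucleistol F
Conditions: Et3N·3HF, THF, rt, subdued light
Reagents that add atoms: none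
Why: Fluoride-driven desilylation frees three phenols and the primary alcohol through Si–F bond formation, and the weakly acidic reagent avoids phenoxides, so neither O1–C2 nor the E-alkene is disturbed.

**Compound list**
1 | 4-bromo-2-methoxyphenol | COc1cc(Br)ccc1O | starting material
2 | allyl bromide | C=CCBr | starting material
3 | 1-(allyloxy)-4-bromo-2-methoxybenzene | C=CCOc1ccc(Br)cc1OC | intermediate
4 | 6-allyl-4-bromo-2-methoxycyclohexa-2,4-dien-1-one (racemic, not isolated) | C=CCC1C=C(Br)C=C(OC)C1=O | intermediate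
5 | 2-allyl-4-bromo-6-methoxyphenol | C=CCc1cc(Br)cc(OC)c1O | intermediate
6 | 1-allyl-5-bromo-3-methoxy-2-(methoxymethoxy)benzene | C=CCc1cc(Br)cc(OC)c1OCOC | intermediate
7 | 3-[5-bromo-3-methoxy-2-(methoxymethoxy)phenyl]propane-1,2-diol (racemic, not isolated) | OCC(O)Cc1cc(Br)cc(OC)c1OCOC | intermediate
8 | 2-[5-bromo-3-methoxy-2-(methoxymethoxy)phenyl]acetaldehyde | O=CCc1cc(Br)cc(OC)c1OCOC | intermediate
9 | 2-[5-bromo-3-methoxy-2-(methoxymethoxy)phenyl]acetic acid | OC(=O)Cc1cc(Br)cc(OC)c1OCOC | intermediate
10 | (S)-4-benzyloxazolidin-2-one | O=C1N[C@@H](Cc2ccccc2)CO1 | starting material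
11 | 2-[5-bromo-3-methoxy-2-(methoxymethoxy)phenyl]acetic pivalic anhydride (not isolated) | CC(C)(C)C(=O)OC(=O)Cc1cc(Br)cc(OC)c1OCOC | intermediate
12 | (S)-4-benzyl-3-{2-[5-bromo-3-methoxy-2-(methoxymethoxy)phenyl]acetyl}oxazolidin-2-one | O=C1OC[C@H](Cc2ccccc2)N1C(=O)Cc1cc(Br)cc(OC)c1OCOC | intermediate
13 | syringaldehyde | COc1cc(C=O)cc(OC)c1O | starting material
14 | 3,5-dimethoxy-4-(methoxymethoxy)benzaldehyde | COCOc1c(OC)cc(C=O)cc1OC | intermediate
15 | [3,5-dimethoxy-4-(methoxymethoxy)phenyl]methanol | COCOc1c(OC)cc(CO)cc1OC | intermediate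
16 | 5-(bromomethyl)-1,3-dimethoxy-2-(methoxymethoxy)benzene | COCOc1c(OC)cc(CBr)cc1OC | intermediate
17 | sodium Z-enolate of 12 (not isolated) | [Na+].[O-]/C(=C\c1cc(Br)cc(OC)c1OCOC)N1[C@@H](Cc2ccccc2)COC1=O | intermediate
18 | (S)-4-benzyl-3-{(S)-2-[5-bromo-3-methoxy-2-(methoxymethoxy)phenyl]-3-[3,5-dimethoxy-4-(methoxymethoxy)phenyl]propanoyl}oxazolidin-2-one | O=C1OC[C@H](Cc2ccccc2)N1C(=O)[C@@H](Cc1cc(OC)c(OCOC)c(OC)c1)c1cc(Br)cc(OC)c1OCOC | intermediate
19 | (S)-2-[5-bromo-3-methoxy-2-(methoxymethoxy)phenyl]-3-[3,5-dimethoxy-4-(methoxymethoxy)phenyl]propan-1-ol | COCOc1c(OC)cc(C[C@H](CO)c2cc(Br)cc(OC)c2OCOC)cc1OC | intermediate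
20 | (S)-4-bromo-2-[1-hydroxy-3-(4-hydroxy-3,5-dimethoxyphenyl)propan-2-yl]-6-methoxyphenol | COc1cc(C[C@H](CO)c2cc(Br)cc(OC)c2O)cc(OC)c1O | intermediate
21 | (S)-4-[2-(5-bromo-2-hydroxy-3-methoxyphenyl)-3-hydroxypropylidene]-2,6-dimethoxycyclohexa-2,5-dien-1-one (not isolated) | COC1=CC(=C[C@H](CO)c2cc(Br)cc(OC)c2O)C=C(OC)C1=O | intermediate
22 | 4-[(2R,3S)-5-bromo-3-(hydroxymethyl)-7-methoxy-2,3-dihydrobenzofuran-2-yl]-2,6-dimethoxyphenol | COc1cc([C@@H]2Oc3c(OC)cc(Br)cc3[C@H]2CO)cc(OC)c1O | intermediate
23 | (2R,3S)-5-bromo-2-{4-[(tert-butyldimethylsilyl)oxy]-3,5-dimethoxyphenyl}-3-{[(tert-butyldimethylsilyl)oxy]methyl}-7-methoxy-2,3-dihydrobenzofuran | COc1cc([C@@H]2Oc3c(OC)cc(Br)cc3[C@H]2CO[Si](C)(C)C(C)(C)C)cc(OC)c1O[Si](C)(C)C(C)(C)C | intermediate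
24 | 3,5-dihydroxybenzaldehyde | O=Cc1cc(O)cc(O)c1 | starting material
25 | 3,5-bis[(tert-butyldimethylsilyl)oxy]benzaldehyde | O=Cc1cc(O[Si](C)(C)C(C)(C)C)cc(O[Si](C)(C)C(C)(C)C)c1 | intermediate
26 | 3,5-bis[(tert-butyldimethylsilyl)oxy]styrene | C=Cc1cc(O[Si](C)(C)C(C)(C)C)cc(O[Si](C)(C)C(C)(C)C)c1 | intermediate
27 | tetrakis-O-(tert-butyldimethylsilyl)gnetucleistol F | COc1cc([C@@H]2Oc3c(OC)cc(/C=C/c4cc(O[Si](C)(C)C(C)(C)C)cc(O[Si](C)(C)C(C)(C)C)c4)cc3[C@H]2CO[Si](C)(C)C(C)(C)C)cc(OC)c1O[Si](C)(C)C(C)(C)C | intermediate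
28 | gnetucleistol F | COc1cc([C@@H]2Oc3c(OC)cc(/C=C/c4cc(O)cc(O)c4)cc3[C@H]2CO)cc(OC)c1O | target

**Totals**
- Total step count: 18.
- Longest linear sequence: 13 steps (1–6, 10–14, 17, 18).

**Steps most likely to fail**

1. Step 13.
   - What may go wrong:
     - The oxidation may stray to the ring A phenol, giving hydrogen loss at C3 or radical coupling.
     - The quinone methide may tautomerise to the vinylphenol, erasing the C3 configuration.
     - The product may be dehydrogenated a second time towards the benzofuran.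
   - Fallback (sets out from 9 and 14, returns at 22): the same quinone methide is reached without any oxidant, by ionising a benzylic alcohol.
     - Acid 9 is coupled through anhydride 11 with commercial (R)-4-benzyloxazolidin-2-one to give the antipodal-auxiliary imide F1.
     - Enolisation with Bu2BOTf/i-Pr2NEt (CH2Cl2, −78 °C) and Evans syn-aldol addition to aldehyde 14 give the syn-aldol F2.
     - The boron aldol uses the enolate face opposite to that of the chelated alkylation, which is why the R auxiliary gives the same C3 configuration.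
     - LiBH4 releases the auxiliary and gives the 1,3-diol F3.
     - HCl in MeOH strips both acetals to the tetraol F4. Its benzylic hydroxyl, para to the free syringyl OH, ionises under the same acid to the O-protonated form of 21, and the ring A phenol captures it to give 22.
     - The carbinol configuration is erased at that point, and C3 again sets the trans geometry.

2. Step 10.
   - What may go wrong:
     - The arylacetyl imide enolate may fragment to a ketene with loss of the auxiliary if it warms before it is alkylated.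
     - The ortho-substituted aryl group may slow the alkylation.
     - Residual base may deprotonate the acidic alpha-aryl position and erode the diastereomeric purity.
     - The electron-rich benzylic bromide may decompose.
   - Fallback (sets out from 9 and 14, returns at 19): the stereocentre is set by hydrogenation instead of alkylation.
     - Perkin condensation of 9 with 14 (Ac2O, Et3N, 110 °C) gives the E-2,3-diarylacrylic acid F5.
     - Asymmetric hydrogenation with a cationic complex [Ir(cod)(L)]BArF (L = chiral spiro phosphine–oxazoline of the SpinPHOX type, enantiomer chosen to give S; H2, Et3N, MeOH) gives the S-2,3-diarylpropanoic acid F6.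
     - BH3·THF reduces F6 to 19.

3. Step 17.
   - What may go wrong:
     - Oxidative addition into the electron-rich bromide may be slow.
     - Insertion may occur with the 1,1-diaryl regiochemistry.
     - Phenolic silyl groups may be lost on prolonged heating.
   - Fallback (sets out from 23 and 25, returns at 27): the alkene is built by olefination.
     - Bromine–lithium exchange on 23 (n-BuLi, THF, −78 °C) and quenching with DMF give the C5 carbaldehyde F7.
     - Aldehyde 25 is reduced (NaBH4) to the benzylic alcohol F8.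
     - F8 is brominated (CBr4, PPh3) to the benzylic bromide F9.
     - F9 is heated with P(OEt)3 (Michaelis–Arbuzov reaction) to give the diethyl benzylphosphonate F10.
     - Horner–Wadsworth–Emmons olefination of F7 with F10 (LiN(SiMe3)2, THF, −78 to 0 °C) gives E-alkene 27.

**Further compounds**
F1 | step 13 | (R)-4-benzyl-3-{2-[5-bromo-3-methoxy-2-(methoxymethoxy)phenyl]acetyl}oxazolidin-2-one | O=C1OC[C@@H](Cc2ccccc2)N1C(=O)Cc1cc(Br)cc(OC)c1OCOC
F2 | step 13 | (R)-4-benzyl-3-{(2R,3R)-2-[5-bromo-3-methoxy-2-(methoxymethoxy)phenyl]-3-[3,5-dimethoxy-4-(methoxymethoxy)phenyl]-3-hydroxypropanoyl}oxazolidin-2-one | O=C1OC[C@@H](Cc2ccccc2)N1C(=O)[C@@H]([C@@H](O)c1cc(OC)c(OCOC)c(OC)c1)c1cc(Br)cc(OC)c1OCOC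
F3 | step 13 | (1R,2S)-2-[5-bromo-3-methoxy-2-(methoxymethoxy)phenyl]-1-[3,5-dimethoxy-4-(methoxymethoxy)phenyl]propane-1,3-diol | OC[C@@H]([C@@H](O)c1cc(OC)c(OCOC)c(OC)c1)c1cc(Br)cc(OC)c1OCOC
F4 | step 13 | (1R,2S)-2-(5-bromo-2-hydroxy-3-methoxyphenyl)-1-(4-hydroxy-3,5-dimethoxyphenyl)propane-1,3-diol | OC[C@@H]([C@@H](O)c1cc(OC)c(O)c(OC)c1)c1cc(Br)cc(OC)c1O
F5 | step 10 | (E)-2-[5-bromo-3-methoxy-2-(methoxymethoxy)phenyl]-3-[3,5-dimethoxy-4-(methoxymethoxy)phenyl]acrylic acid | OC(=O)/C(=C/c1cc(OC)c(OCOC)c(OC)c1)c1cc(Br)cc(OC)c1OCOC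
F6 | step 10 | (S)-2-[5-bromo-3-methoxy-2-(methoxymethoxy)phenyl]-3-[3,5-dimethoxy-4-(methoxymethoxy)phenyl]propanoic acid | OC(=O)[C@@H](Cc1cc(OC)c(OCOC)c(OC)c1)c1cc(Br)cc(OC)c1OCOC
F7 | step 17 | (2R,3S)-2-{4-[(tert-butyldimethylsilyl)oxy]-3,5-dimethoxyphenyl}-3-{[(tert-butyldimethylsilyl)oxy]methyl}-7-methoxy-2,3-dihydrobenzofuran-5-carbaldehyde | COc1cc([C@@H]2Oc3c(OC)cc(C=O)cc3[C@H]2CO[Si](C)(C)C(C)(C)C)cc(OC)c1O[Si](C)(C)C(C)(C)C
F8 | step 17 | {3,5-bis[(tert-butyldimethylsilyl)oxy]phenyl}methanol | OCc1cc(O[Si](C)(C)C(C)(C)C)cc(O[Si](C)(C)C(C)(C)C)c1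
F9 | step 17 | 1-(bromomethyl)-3,5-bis[(tert-butyldimethylsilyl)oxy]benzene | BrCc1cc(O[Si](C)(C)C(C)(C)C)cc(O[Si](C)(C)C(C)(C)C)c1
F10 | step 17 | diethyl {3,5-bis[(tert-butyldimethylsilyl)oxy]benzyl}phosphonate | CCOP(=O)(Cc1cc(O[Si](C)(C)C(C)(C)C)cc(O[Si](C)(C)C(C)(C)C)c1)OCC
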